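**Retrosynthetic overview**
The target is ring A (an acylphloroglucinol) fused to a six-membered lactone (O1, C2, C3, C4, C4a, C8a) with a 4S phenyl group; the last disconnection removes two benzyl ethers from O5 and O7.
The lactone is opened at C2–C3. The enabling feature is that C2 hangs on the phenolic O1 of ring A, ortho to C4a, and C4 is a benzylic CH. C4–H can therefore come as hydride to a C4=C3 1,1-diarylethene, which puts copper on C3, five atoms from a phenyl carbonate carbon on O1.
The C8 dihydrochalcone ketone is carried as the chalcone. The same CuH catalyst should reduce it 1,4 to a silyl enol ether, which masks the ketone during the key event and is hydrolysed on work-up.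
The carbonate precursor comes from a Claisen–Schmidt condensation with 4-methoxybenzaldehyde, a Suzuki–Miyaura coupling with a 1-phenylethenylboronate and an iodination ortho to the free hydroxyl of phloroacetophenone 4,6-dibenzyl ether.
Ring order: ring A, the anisyl ring and the phenyl ring are bought; the lactone ring is the only ring formed (step 6).

Key step: step 6

Assumption: the (R)-enantiomer of DTBM-SEGPHOS is taken to deliver the 4S configuration; should the opposite sense be found, the (S)-ligand is used with no other change.

**Route**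

Step 1
Reactants: 1 1-(2,4,6-trihydroxyphenyl)ethan-1-one
Product: 2 1-[2,4-bis(benzyloxy)-6-hydroxyphenyl]ethan-1-one
Conditions: BnBr (2.1 equiv), K2CO3 (2.2 equiv), DMF, 0 °C to rt
Reagents that add atoms: benzyl bromide, BrCc1ccccc1
Why: Williamson ether synthesis in which the para hydroxyl and one ortho hydroxyl should be alkylated, while the last ortho hydroxyl is held back by its hydrogen bond to the acetyl carbonyl.

Step 2
Reactants: 2 1-[2,4-bis(benzyloxy)-6-hydroxyphenyl]ethan-1-one
Product: 3 1-[4,6-bis(benzyloxy)-2-hydroxy-3-iodophenyl]ethan-1-one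
Conditions: NIS (1.0 equiv), TFA (cat.), MeCN, 0 °C, dark
Reagents that add atoms: N-iodosuccinimide, O=C1CCC(=O)N1I
Why: Electrophilic aromatic iodination, expected at the ring position ortho to the free hydroxyl, which is the less hindered of the two activated positions (the other lies between two benzyloxy groups).

Step 3
Reactants: 3 1-[4,6-bis(benzyloxy)-2-hydroxy-3-iodophenyl]ethan-1-one; 4 4,4,5,5-tetramethyl-2-(1-phenylethenyl)-1,3,2-dioxaborolane
Product: 5 1-[4,6-bis(benzyloxy)-2-hydroxy-3-(1-phenylethenyl)phenyl]ethan-1-one
Conditions: Pd(OAc)2 (5 mol %), SPhos (10 mol %), K3PO4 (3 equiv), toluene/H2O 10:1, 80 °C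
Reagents that add atoms: none
Why: Suzuki–Miyaura cross-coupling, for which a dialkylbiarylphosphine ligand should cope with the doubly ortho-substituted aryl iodide and the free phenol is tolerated as its phenoxide.

Step 4
Reactants: 5 1-[4,6-bis(benzyloxy)-2-hydroxy-3-(1-phenylethenyl)phenyl]ethan-1-one; 6 4-methoxybenzaldehyde
Product: 7 (2E)-1-[4,6-bis(benzyloxy)-2-hydroxy-3-(1-phenylethenyl)phenyl]-3-(4-methoxyphenyl)prop-2-en-1-one
Conditions: KOH (50 % aq., 5 equiv), EtOH/THF, rt; then 1 M HCl to pH 5
Reagents that add atoms: none
Why: Claisen–Schmidt condensation of the methyl ketone with a non-enolisable aldehyde, in which E1cB dehydration should give the E enone and the 1,1-diarylethene is inert to base.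

Step 5
Reactants: 7 (2E)-1-[4,6-bis(benzyloxy)-2-hydroxy-3-(1-phenylethenyl)phenyl]-3-(4-methoxyphenyl)prop-2-en-1-one
Product: 8 3,5-bis(benzyloxy)-2-[(2E)-3-(4-methoxyphenyl)prop-2-enoyl]-6-(1-phenylethenyl)phenyl phenyl carbonate
Conditions: PhOCOCl (1.5 equiv), Et3N (2 equiv), DMAP (10 mol %), CH2Cl2, 0 °C to rt
Reagents that add atoms: phenyl chloroformate, O=C(Cl)Oc1ccccc1
Why: O-acylation of the only free phenol with a chloroformate under nucleophilic (DMAP) catalysis; the enone has no enolisable α-CH, so no Baker–Venkataraman-type acyl shift can follow.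

Step 6
Reactants: 8 3,5-bis(benzyloxy)-2-[(2E)-3-(4-methoxyphenyl)prop-2-enoyl]-6-(1-phenylethenyl)phenyl phenyl carbonate
Product: 11 (4S)-5,7-bis(benzyloxy)-8-[3-(4-methoxyphenyl)propanoyl]-4-phenyl-3,4-dihydro-2H-chromen-2-one, via silyl enol ether carbonate 9 (not isolated), via lactone silyl enol ether 10 (not isolated)
Conditions: Cu(OAc)2 (5 mol %), (R)-DTBM-SEGPHOS (5.5 mol %), (MeO)2MeSiH (4 equiv), THF, rt then 40 °C; then 1 M HCl, THF, 0 °C
Reagents that add atoms: none
Why: Proposed new method: L*CuH (formed from Cu(OAc)2, the bisphosphine and the silane) first reduces the enone 1,4 and the copper enolate is silylated by the silane to 9, so the ketone is masked against 1,2-reduction, and L*CuH then adds across the 1,1-diarylethene with hydride to the internal carbon (C4) and copper to the terminal CH2 (C3); this primary alkylcopper attacks the carbonate carbon held on O1 and expels phenoxide, and L*CuOPh is returned to L*CuH by the silane. The closest known reaction types are the CuH-catalysed enantioselective anti-Markovnikov hydrofunctionalisation of 1,1-disubstituted alkenes and the CuH-catalysed hydrocarboxylation of alkenes with fluoroformates, from which the step differs in the intramolecular capture by an aryl carbonate. The lactone ring is closed by the C3 to C2 bond in a 6-exo-trig addition-elimination. The C4 stereocentre is set under catalyst control in the hydrocupration, where the ligand pocket must tell the coplanar phenyl group from ring A, which its two ortho oxygen substituents twist out of the alkene plane. The step needs regioselectivity (copper on C3, secured by the steric bar to a tertiary diarylalkylcopper), chemoselectivity (the alkylcopper has no proton source and no other electrophile within reach, so it should wait for the carbonate) and face selectivity (ligand). If the tetrahedral intermediate expels the ring A aryloxide in place of phenoxide, the phenyl ester so formed should relactonise to the same product.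

Step 7
Reactants: 11 (4S)-5,7-bis(benzyloxy)-8-[3-(4-methoxyphenyl)propanoyl]-4-phenyl-3,4-dihydro-2H-chromen-2-one
Product: 12 (4S)-5,7-dihydroxy-8-[3-(4-methoxyphenyl)propanoyl]-4-phenyl-3,4-dihydro-2H-chromen-2-one
Conditions: H2 (1 atm), Pd/C (10 wt %), EtOAc, rt
Reagents that add atoms: none
Why: Hydrogenolysis of the two benzyl aryl ethers in an aprotic solvent, which should spare the lactone, the hindered aryl ketone, the anisole and the C4 centre (no heteroatom on C4, neutral medium).

**Compound list**
1 | 1-(2,4,6-trihydroxyphenyl)ethan-1-one | CC(=O)c1c(O)cc(O)cc1O | starting material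
2 | 1-[2,4-bis(benzyloxy)-6-hydroxyphenyl]ethan-1-one | CC(=O)c1c(O)cc(OCc2ccccc2)cc1OCc1ccccc1 | intermediate
3 | 1-[4,6-bis(benzyloxy)-2-hydroxy-3-iodophenyl]ethan-1-one | CC(=O)c1c(O)c(I)c(OCc2ccccc2)cc1OCc1ccccc1 | intermediate
4 | 4,4,5,5-tetramethyl-2-(1-phenylethenyl)-1,3,2-dioxaborolane | C=C(B1OC(C)(C)C(C)(C)O1)c1ccccc1 | starting material
5 | 1-[4,6-bis(benzyloxy)-2-hydroxy-3-(1-phenylethenyl)phenyl]ethan-1-one | CC(=O)c1c(O)c(C(=C)c2ccccc2)c(OCc2ccccc2)cc1OCc1ccccc1 | intermediate
6 | 4-methoxybenzaldehyde | COc1ccc(C=O)cc1 | starting material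
7 | (2E)-1-[4,6-bis(benzyloxy)-2-hydroxy-3-(1-phenylethenyl)phenyl]-3-(4-methoxyphenyl)prop-2-en-1-one | COc1ccc(/C=C/C(=O)c2c(O)c(C(=C)c3ccccc3)c(OCc3ccccc3)cc2OCc2ccccc2)cc1 | intermediate
8 | 3,5-bis(benzyloxy)-2-[(2E)-3-(4-methoxyphenyl)prop-2-enoyl]-6-(1-phenylethenyl)phenyl phenyl carbonate | COc1ccc(/C=C/C(=O)c2c(OC(=O)Oc3ccccc3)c(C(=C)c3ccccc3)c(OCc3ccccc3)cc2OCc2ccccc2)cc1 | intermediate
9 | 3,5-bis(benzyloxy)-2-{(1Z)-1-[dimethoxy(methyl)silyloxy]-3-(4-methoxyphenyl)prop-1-en-1-yl}-6-(1-phenylethenyl)phenyl phenyl carbonate | COc1ccc(C/C=C(\O[Si](C)(OC)OC)c2c(OC(=O)Oc3ccccc3)c(C(=C)c3ccccc3)c(OCc3ccccc3)cc2OCc2ccccc2)cc1 | intermediate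
10 | (4S)-5,7-bis(benzyloxy)-8-{(1Z)-1-[dimethoxy(methyl)silyloxy]-3-(4-methoxyphenyl)prop-1-en-1-yl}-4-phenyl-3,4-dihydro-2H-chromen-2-one | COc1ccc(C/C=C(\O[Si](C)(OC)OC)c2c(OCc4ccccc4)cc(OCc4ccccc4)c3c2OC(=O)C[C@H]3c2ccccc2)cc1 | intermediate
11 | (4S)-5,7-bis(benzyloxy)-8-[3-(4-methoxyphenyl)propanoyl]-4-phenyl-3,4-dihydro-2H-chromen-2-one | COc1ccc(CCC(=O)c2c(OCc4ccccc4)cc(OCc4ccccc4)c3c2OC(=O)C[C@H]3c2ccccc2)cc1 | intermediate
12 | (4S)-5,7-dihydroxy-8-[3-(4-methoxyphenyl)propanoyl]-4-phenyl-3,4-dihydro-2H-chromen-2-one | COc1ccc(CCC(=O)c2c(O)cc(O)c3c2OC(=O)C[C@H]3c2ccccc2)cc1 | target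

**Step count and risks**
Total step count: 7. Longest linear sequence: 7 steps (1 to 12).

Steps most likely to fail:

Step 6 (proposed method). Several processes could defeat it. The transient copper enolate could be C-acylated by the neighbouring carbonate before it is silylated, which would consume the tether. Hydride could attack the carbonate directly. Hydrocupration of the hindered alkene could be so slow that the alkylcopper is only protonated on work-up. The two alkene faces could be told apart poorly. The fallback uses known chemistry, sets out from phenol 7 and leaves out 8 to 11. A palladium-catalysed enantioselective intramolecular hydroesterification of the 2-(1-arylethenyl)phenol with CO (Pd(OAc)2, chiral bisphosphine, CO, TsOH cat., toluene, 60 °C), a reaction type established for this substrate class, should give the chalcone lactone (4S)-5,7-bis(benzyloxy)-8-[(2E)-3-(4-methoxyphenyl)prop-2-enoyl]-4-phenyl-3,4-dihydro-2H-chromen-2-one F1. In it the lactone carbonyl carbon comes from CO and the enone is untouched. Hydrogenation (H2, Pd/C, EtOAc, rt) should then saturate the enone C=C and cleave both benzyl ethers in one operation, which comes back to the route at target 12.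

Step 3. The α-styrylboronate may be lost to protodeboronation or oligomerisation, and transmetalation at the doubly ortho-flanked iodide may be slow enough for hydrodeiodination to take over. The fallback sets out from iodide 3 and uses a palladium-catalysed coupling with commercial acetophenone N-tosylhydrazone (Pd2(dba)3, XPhos, LiOtBu, dioxane, 90 °C). A palladium carbene forms, the aryl group migrates to the carbene carbon and β-hydride elimination releases the 1,1-diarylethene, so no vinylboron reagent is needed. The path comes back to the route at 5 and makes no compound outside the list (F0).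

Step 2. Iodination may take place at the other free ring position, between the two benzyloxy groups, or twice. The fallback sets out from 1, in which the two free ring positions are equivalent. Iodination (NIS, 1.0 equiv, THF, −20 °C) should give 1-(2,4,6-trihydroxy-3-iodophenyl)ethan-1-one F2 without a regiochemical question. Dibenzylation (BnBr 2.1 equiv, K2CO3, DMF) should then take the para hydroxyl and the less hindered ortho hydroxyl, because the remaining hydroxyl is wedged between iodine and the hydrogen-bonding acetyl group. This comes back to the route at 3.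

Further compounds
F1 | step 6 | (4S)-5,7-bis(benzyloxy)-8-[(2E)-3-(4-methoxyphenyl)prop-2-enoyl]-4-phenyl-3,4-dihydro-2H-chromen-2-one | COc1ccc(/C=C/C(=O)c2c(OCc4ccccc4)cc(OCc4ccccc4)c3c2OC(=O)C[C@H]3c2ccccc2)cc1
F0 | step 3 | none | none
F2 | step 2 | 1-(2,4,6-trihydroxy-3-iodophenyl)ethan-1-one | CC(=O)c1c(O)cc(O)c(I)c1O
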